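Assumption: (S)-(+)-linalool is used as the commercial single enantiomer (≥98% ee grade); locants C1–C15 are nerolidol locants (ring = C6–C11, Br on C8 and C10).

## Retrosynthetic overview

1. C3 is bought, not made: (S)-linalool 1. The C8–C9 bond is disconnected to prenyl bromide 2 (Z-selective allylpotassium alkylation via 3 and 4), giving (3S,6Z)-nerolidyl acetate 5.
2. The only ring (C6–C11 bond) comes from 5 by a bromonium-initiated cation–olefin cyclisation that mirrors the haloperoxidase pathway, giving endocyclic alkene 6. The 6Z olefin is deliberate: the target has the side chain trans to C10–Br, and chair closure of a Z olefin puts the chain axial.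
3. A second Br+ in the same flask (bromonium–ene on C7=C8) installs C8–Br cis to the side chain and the exocyclic methylene, giving 7.
4. Acetate removal gives the target 8.

## Route

Step 1
Reactants: 1 (S)-(+)-linalool; 2 prenyl bromide (1-bromo-3-methylbut-2-ene)
Product: 5 (3S,6Z)-nerolidyl acetate, via dipotassium linalool C,O-dianion 3 (not isolated), via potassium (3S,6Z)-nerolidolate 4 (not isolated)
Conditions: n-BuLi (2.2 equiv), KOt-Bu (2.2 equiv), THF/hexane, −78 → −50 °C, 3 h; 2 (1.05 equiv), −78 °C; Ac2O (4 equiv), −78 → 0 °C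
Reagents that add atoms: acetic anhydride, CC(=O)OC(C)=O
Why: Proposed new method: the first base equivalent forms the alkoxide and the Schlosser superbase then removes a proton from a terminal allylic methyl of 1 to give allylpotassium 3, which adopts the favoured endo form (chain cis to the CH2K terminus) and is alkylated by 2 at that unsubstituted terminus (SN2) to give 4 with the 6Z olefin, the untouched (3S)-alkoxide then being acetylated in the same flask; the closest known reactions are endo(Z)-selective electrophile capture of superbase-metalated prenyl termini and C-prenylation of metalated limonene or alkenol dianions.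

Step 2
Reactants: 5 (3S,6Z)-nerolidyl acetate
Product: 7 (3S)-5-[(1S,3R,5R)-3,5-dibromo-2,2-dimethyl-6-methylidenecyclohexyl]-3-methylpent-1-en-3-yl acetate, via endocyclic monobromide 6 (not isolated)
Conditions: DBDMH (1.05 equiv), chiral BINOL-derived thiophosphoramide Lewis base (10 mol %, the antipode that attacks the C10 Re face), toluene/CH2Cl2 3:1, −78 °C, 3 h; then −78 → −30 °C, 2 h
Reagents that add atoms: 1,3-dibromo-5,5-dimethylhydantoin (DBDMH), CC1(C)N(Br)C(=O)N(Br)C1=O
Why: Proposed new method: catalyst-bound Br+ adds to the Re face of C10 of the terminal alkene (sets 10R), the 6Z olefin attacks C11 anti through a chair with the side chain axial (sets C6, chain trans to Br), and loss of the axial H-8 to the hydantoin anion gives 6; the N–Br left on the reagent then forms a bromiranium ion on C7=C8 anti to the axial C11 methyl, i.e. cis to the pseudo-axial chain, and loss of a proton from the C7 methyl (C6–H is pseudo-equatorial and misaligned) gives the exocyclic methylene and the 8R allylic bromide; the closest known reactions are Lewis-base-catalysed enantioselective bromonium polyene cyclisation with DBDMH and ionic ene-type halogenation of trisubstituted alkenes, the two events proposed for the biosynthesis.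

Step 3
Reactants: 7 (3S)-5-[(1S,3R,5R)-3,5-dibromo-2,2-dimethyl-6-methylidenecyclohexyl]-3-methylpent-1-en-3-yl acetate
Product: 8 (3S)-5-[(1S,3R,5R)-3,5-dibromo-2,2-dimethyl-6-methylidenecyclohexyl]-3-methylpent-1-en-3-ol (target)
Conditions: DIBAL-H (2.5 equiv), CH2Cl2, −78 °C, 30 min; aq. Rochelle salt, 0 °C
Reagents that add atoms: none
Why: DIBAL-H reductive cleavage of the ester is fast at −78 °C and needs neither base nor nucleophile, so the secondary allylic bromide, the neopentylic bromide, both alkenes and all four stereocentres are left as they are; no new stereocentre is formed.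

## Compound list

1 | (S)-(+)-linalool, (3S)-3,7-dimethylocta-1,6-dien-3-ol | C=C[C@@](C)(O)CCC=C(C)C | starting material
2 | prenyl bromide, 1-bromo-3-methylbut-2-ene | CC(C)=CCBr | starting material
3 | dipotassium (2E,6S)-2,6-dimethyl-6-oxidoocta-2,7-dien-1-ide (endo allylpotassium alkoxide of linalool) | C=C[C@@](C)([O-])CC/C=C(/C)[CH2-].[K+].[K+] | intermediate
4 | potassium (3S,6Z)-3,7,11-trimethyldodeca-1,6,10-trien-3-olate | C=C[C@@](C)([O-])CC/C=C(/C)CCC=C(C)C.[K+] | intermediate
5 | (3S,6Z)-3,7,11-trimethyldodeca-1,6,10-trien-3-yl acetate | C=C[C@@](C)(OC(C)=O)CC/C=C(/C)CCC=C(C)C | intermediate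
6 | (3S)-5-[(1R,5R)-5-bromo-2,6,6-trimethylcyclohex-2-en-1-yl]-3-methylpent-1-en-3-yl acetate (chain and Br trans) | C=C[C@@](C)(OC(C)=O)CC[C@@H]1C(C)=CC[C@@H](Br)C1(C)C | intermediate
7 | (3S)-5-[(1S,3R,5R)-3,5-dibromo-2,2-dimethyl-6-methylidenecyclohexyl]-3-methylpent-1-en-3-yl acetate | C=C[C@@](C)(OC(C)=O)CC[C@@H]1C(=C)[C@H](Br)C[C@@H](Br)C1(C)C | intermediate
8 | (3S)-5-[(1S,3R,5R)-3,5-dibromo-2,2-dimethyl-6-methylidenecyclohexyl]-3-methylpent-1-en-3-ol (chain cis to C5–Br, trans to C3–Br) | C=C[C@@](C)(O)CC[C@@H]1C(=C)[C@H](Br)C[C@@H](Br)C1(C)C | target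

## Step count and risks

Total step count: 3. Longest linear sequence: 3 steps (1 → 5 → 7 → 8).

The three steps most likely to fail (step 2 is the most exposed):

**Step 1.** The metalation may occur at the allylic CH2 (C5) instead of the methyl, the allyl anion may be alkylated at its substituted terminus or on oxygen, and the Z:E ratio may be lower than hoped. The fallback sets out from 1 and comes back at 5 without any C–H metalation:
- Ozonolysis of only the trisubstituted alkene of 1 (O3, CH2Cl2/MeOH, −78 °C, indicator end-point; Me2S) gives (5S)-5-ethenyl-5-methyloxolan-2-ol F1.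
- Still–Gennari olefination of F1 (methyl 2-[bis(2,2,2-trifluoroethoxy)phosphoryl]propanoate, KHMDS, 18-crown-6, THF, −78 °C) gives methyl (2Z,6S)-6-hydroxy-2,6-dimethylocta-2,7-dienoate F2.
- DIBAL-H reduces F2 to (2Z,6S)-2,6-dimethylocta-2,7-diene-1,6-diol F3.
- MsCl, LiCl, s-collidine in DMF at 0 °C converts only the primary allylic hydroxyl of F3 into the chloride (3S,6Z)-8-chloro-3,7-dimethylocta-1,6-dien-3-ol F4.
- After O-deprotonation with n-BuLi, F4 is coupled with prenylbarium chloride (Rieke barium, prenyl chloride, THF, −78 °C), α,α′-selectively and with retention of olefin geometry, to give (3S,6Z)-nerolidol F5.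
- F5 is acetylated (Ac2O, DMAP, Et3N) to 5.

**Step 2.** Enantioface control by the catalyst is untested with proton-loss termination. Exocyclic and C6=C7 alkene isomers of 6 would be carried into the second bromination as wrong products. The face of attack at C8 is substrate-controlled and could give the C8 epimer. The fallback sets out from 5, comes back at 6, and separates the two brominations:
- Mercury(II)-induced cyclisation of 5 with Hg(OTf)2 bound to a chiral bis(oxazoline) (MeNO2/CH2Cl2, −78 °C; aq. NaBr) gives (3S)-5-[(1R,5R)-5-(bromomercurio)-2,6,6-trimethylcyclohex-2-en-1-yl]-3-methylpent-1-en-3-yl acetate F6.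
- Radical bromodemercuration of F6 (Br2, LiBr, pyridine, O2, 0 °C) replaces Hg by Br, mainly with retention, to give 6, which is now isolated and freed of alkene isomers and the C10 epimer.
- 6 is then brominated on its own (DBDMH 0.5 equiv, Ph3P=S 5 mol %, CH2Cl2, −40 °C) to 7, which allows the Br+ carrier to be chosen for C8 selectivity.

**Step 3.** Hydride could attack the allylic bromide (reduction or SN2′), or the allylic bromide could isomerise on work-up. The fallback sets out from 4 and comes back at 8, avoiding any ester: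
- Alkoxide 4 is quenched with Et3SiCl instead of Ac2O to give (3S,6Z)-nerolidyl triethylsilyl ether F7.
- The same DBDMH cascade on F7 gives the silyl ether of the target, triethyl{[(3S)-5-[(1S,3R,5R)-3,5-dibromo-2,2-dimethyl-6-methylidenecyclohexyl]-3-methylpent-1-en-3-yl]oxy}silane F8.
- HF·pyridine (THF, 0 °C) cleaves the Si–O bond of F8 to give 8.

## Further compounds

F1 | step 1 | (5S)-5-ethenyl-5-methyloxolan-2-ol (anomer mixture) | C=C[C@@](C)(O1)CCC1O
F2 | step 1 | methyl (2Z,6S)-6-hydroxy-2,6-dimethylocta-2,7-dienoate | C=C[C@@](C)(O)CC/C=C(/C)C(=O)OC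
F3 | step 1 | (2Z,6S)-2,6-dimethylocta-2,7-diene-1,6-diol | C=C[C@@](C)(O)CC/C=C(/C)CO
F4 | step 1 | (3S,6Z)-8-chloro-3,7-dimethylocta-1,6-dien-3-ol | C=C[C@@](C)(O)CC/C=C(/C)CCl
F5 | step 1 | (3S,6Z)-nerolidol, (3S,6Z)-3,7,11-trimethyldodeca-1,6,10-trien-3-ol | C=C[C@@](C)(O)CC/C=C(/C)CCC=C(C)C
F6 | step 2 | (3S)-5-[(1R,5R)-5-(bromomercurio)-2,6,6-trimethylcyclohex-2-en-1-yl]-3-methylpent-1-en-3-yl acetate | C=C[C@@](C)(OC(C)=O)CC[C@@H]1C(C)=CC[C@@H]([Hg]Br)C1(C)C
F7 | step 3 | triethyl{[(3S,6Z)-3,7,11-trimethyldodeca-1,6,10-trien-3-yl]oxy}silane | C=C[C@@](C)(O[Si](CC)(CC)CC)CC/C=C(/C)CCC=C(C)C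
F8 | step 3 | triethyl{[(3S)-5-[(1S,3R,5R)-3,5-dibromo-2,2-dimethyl-6-methylidenecyclohexyl]-3-methylpent-1-en-3-yl]oxy}silane | C=C[C@@](C)(O[Si](CC)(CC)CC)CC[C@@H]1C(=C)[C@H](Br)C[C@@H](Br)C1(C)C
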